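Target ⇐ O15-acetylation of the 14-propanoate 13,15-diol ⇐ new boron-templated propanoate opening at C14 (inversion) of the (13S,14S)-13,14-epoxy-15-ol; this step makes the C14–O ester bond, fixes 14R and frees the tertiary 13-OH.
Epoxy alcohol ⇐ Sharpless asymmetric epoxidation of geometrically pure (13E)-copalol (sets C13 and C14; only the allylic-alcohol alkene reacts).
(13E)-Copalol ⇐ terminal alkyne by Negishi methylalumination and hydroxymethylation ⇐ C18 methyl ketone ⇐ oxidative excision of the vinyl group of (+)-manool.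
Rings: rings A and B, with C5, C9, C10 and the C8 exocyclic methylene, are not built but taken intact from commercial (+)-manool; the only ring formed is the oxirane (step 4), reopened in step 5.

Assumption: (+)-manool, a commercial natural labdane of the normal series, is accepted as starting material; labdane numbering is used (decalin C1–C10, side chain C11–C15 on C9, C16 = methyl on C13, C17 = CH2 on C8, C18/C19 = methyls on C4, C20 = methyl on C10), and every compound keeps the (5S,9S,10S) decalin of manool.

Step 1
Reactants: 1 (+)-manool, (5S,9S,10S,13R)-labda-8(17),14-dien-13-ol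
Product: 2 (5S,9S,10S)-14,15-dinorlabd-8(17)-en-13-one (side chain CH2CH2C(=O)CH3)
Conditions: KMnO4 (4 equiv), acetone/H2O (10:1), 0 °C to rt
Reagents that add atoms: none
Why: Permanganate oxidative cleavage, in which the monosubstituted vinyl group next to the tertiary carbinol is dihydroxylated faster than the hindered 1,1-disubstituted C8 methylene and the resulting 13,14,15-triol is cleaved twice, so that C14 and C15 leave as carbonate and C13 becomes the methyl ketone (its oxygen is the old 13-OH) with no ring stereocentre touched.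

Step 2
Reactants: 2 (5S,9S,10S)-14,15-dinorlabd-8(17)-en-13-one
Product: 4 (5S,9S,10S)-15,16-dinorlabd-8(17)-en-13-yne (side chain CH2CH2C≡CH), via enol phosphate 3 (not isolated)
Conditions: LiN(iPr)2 (1.1 equiv), THF, −78 °C; ClP(O)(OEt)2, −78 °C to rt; LiN(iPr)2 (2.3 equiv), THF, −78 °C to rt; H2O
Reagents that add atoms: none
Why: Negishi methyl ketone-to-alkyne conversion, in which kinetic deprotonation at the methyl group, O-phosphorylation to the terminal enol phosphate and amide-induced E2 loss of diethyl phosphate give the terminal alkyne, held as its acetylide by the excess base so that no allene forms.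

Step 3
Reactants: 4 (5S,9S,10S)-15,16-dinorlabd-8(17)-en-13-yne
Product: 7 (5S,9S,10S,13E)-labda-8(17),13-dien-15-ol (copalol of the normal series), via alkenylalane 5 (not isolated), via lithium alkenylaluminate 6 (not isolated)
Conditions: Me3Al (2.5 equiv), Cp2ZrCl2 (0.2 equiv), CH2Cl2, 0 °C to rt; evaporate; n-BuLi (1 equiv), THF/hexane, −78 to 0 °C; (CH2O)n, rt; aq KNaC4H4O6 (potassium sodium tartrate)
Reagents that add atoms: trimethylaluminium, C[Al](C)C; paraformaldehyde (source of formaldehyde), C=O
Why: Negishi zirconium-catalysed carboalumination adds Me and Al syn with aluminium on the terminal carbon (above 98:2), and the derived butyl aluminate adds to formaldehyde with retention at the C–Al carbon, so the new trisubstituted alkene is purely 13E while the hindered 1,1-disubstituted C8 methylene is inert.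

Step 4
Reactants: 7 (5S,9S,10S,13E)-labda-8(17),13-dien-15-ol
Product: 8 (5S,9S,10S,13S,14S)-13,14-epoxylabd-8(17)-en-15-ol
Conditions: Ti(OiPr)4 (10 mol %), L-(+)-diethyl tartrate (12 mol %), t-BuOOH (2 equiv, in decane), 4 Å MS, CH2Cl2, −20 °C
Reagents that add atoms: tert-butyl hydroperoxide, CC(C)(C)OO
Why: Sharpless asymmetric epoxidation, in which the titanium tartrate peroxide complex epoxidises only the allylic-alcohol alkene and, with L-(+)-tartrate, converts an (E)-3-methylalk-2-en-1-ol into the (2S,3S)-type oxirane (the geraniol precedent), here 13S,14S, under reagent control because the decalin stereocentres are remote.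

Step 5
Reactants: 8 (5S,9S,10S,13S,14S)-13,14-epoxylabd-8(17)-en-15-ol
Product: 11 (5S,9S,10S,13S,14R)-13,15-dihydroxylabd-8(17)-en-14-yl propanoate, via epoxy borate 9 (not isolated), via cyclic borate 10 (not isolated)
Conditions: B(OMe)3 (1.5 equiv), EtCO2H (1.2 equiv), EtCO2Cs (2 equiv), 4 Å MS, DMF, 60 °C; then pH 7 phosphate buffer, 0 °C
Reagents that add atoms: propanoic acid, CCC(=O)O; caesium propanoate, CCC(=O)[O-].[Cs+]
Why: Proposed new method: B(OMe)3 esterifies O15 to give borate 9, which blocks Payne rearrangement, holds propanoate on or near boron and activates the oxirane through internal B–O coordination, and because C13 is fully substituted and the buffered medium is non-ionising the carboxylate can only displace the oxirane oxygen from C14 in an SN2 step (inversion, 14S to 14R, while C13 keeps its oxygen and its S configuration), after which the freed O13 alkoxide closes onto boron to give the six-membered borate 10 (the buffer acid removing one methoxide as methanol), which masks both hydroxyls against propanoyl migration until neutral hydrolysis; the closest known reaction types are the trialkyl borate-mediated C2-selective azide and thiolate openings of 2,3-epoxy alcohols and the Cs2CO3/CO2 conversion of 2,3-epoxy alcohols into C1/C2 cyclic carbonates with inversion at C2, whereas a carboxylate nucleophile on a 3,3-disubstituted epoxy alcohol has not been shown in this manifold.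

Step 6
Reactants: 11 (5S,9S,10S,13S,14R)-13,15-dihydroxylabd-8(17)-en-14-yl propanoate
Product: 12 (5S,9S,10S,13S,14R)-15-acetoxy-13-hydroxylabd-8(17)-en-14-yl propanoate (target, CNP0275533.1)
Conditions: Ac2O (1.5 equiv), pyridine, CH2Cl2, 0 °C
Reagents that add atoms: acetic anhydride, CC(=O)OC(C)=O
Why: Chemoselective O-acetylation, in which without an acyl-transfer catalyst only the primary 15-OH reacts (O14 is already esterified and the tertiary 13-OH is inert) and the cold, weakly basic medium leaves no time for propanoyl migration, so no stereocentre is affected.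

Compound list
1 | (+)-manool, (5S,9S,10S,13R)-labda-8(17),14-dien-13-ol | C=C1CC[C@H]2C(C)(C)CCC[C@]2(C)[C@H]1CC[C@@](C)(O)C=C | starting material
2 | (5S,9S,10S)-14,15-dinorlabd-8(17)-en-13-one | C=C1CC[C@H]2C(C)(C)CCC[C@]2(C)[C@H]1CCC(C)=O | intermediate
3 | diethyl (5S,9S,10S)-14,15-dinorlabda-8(17),13(16)-dien-13-yl phosphate (terminal enol phosphate) | C=C1CC[C@H]2C(C)(C)CCC[C@]2(C)[C@H]1CCC(=C)OP(=O)(OCC)OCC | intermediate
4 | (5S,9S,10S)-15,16-dinorlabd-8(17)-en-13-yne | C=C1CC[C@H]2C(C)(C)CCC[C@]2(C)[C@H]1CCC#C | intermediate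
5 | dimethyl[(5S,9S,10S,13E)-15-norlabda-8(17),13-dien-14-yl]alane | C=C1CC[C@H]2C(C)(C)CCC[C@]2(C)[C@H]1CC/C(C)=C/[Al](C)C | intermediate
6 | lithium butyl(dimethyl)[(5S,9S,10S,13E)-15-norlabda-8(17),13-dien-14-yl]aluminate | C=C1CC[C@H]2C(C)(C)CCC[C@]2(C)[C@H]1CC/C(C)=C/[Al-](C)(C)CCCC.[Li+] | intermediate
7 | (5S,9S,10S,13E)-labda-8(17),13-dien-15-ol (copalol, normal series) | C=C1CC[C@H]2C(C)(C)CCC[C@]2(C)[C@H]1CC/C(C)=C/CO | intermediate
8 | (5S,9S,10S,13S,14S)-13,14-epoxylabd-8(17)-en-15-ol | C=C1CC[C@H]2C(C)(C)CCC[C@]2(C)[C@H]1CC[C@]3(C)O[C@H]3CO | intermediate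
9 | dimethyl (5S,9S,10S,13S,14S)-13,14-epoxylabd-8(17)-en-15-yl borate | C=C1CC[C@H]2C(C)(C)CCC[C@]2(C)[C@H]1CC[C@]3(C)O[C@H]3COB(OC)OC | intermediate
10 | cyclic methyl borate of 11 (2-methoxy-1,3,2-dioxaborinane spanning O13 and O15; 13S,14R; 14-propanoate) | C=C1CC[C@H]2C(C)(C)CCC[C@]2(C)[C@H]1CC[C@]3(C)OB(OC)OC[C@H]3OC(=O)CC | intermediate
11 | (5S,9S,10S,13S,14R)-13,15-dihydroxylabd-8(17)-en-14-yl propanoate | C=C1CC[C@H]2C(C)(C)CCC[C@]2(C)[C@H]1CC[C@](C)(O)[C@@H](CO)OC(=O)CC | intermediate
12 | (5S,9S,10S,13S,14R)-15-acetoxy-13-hydroxylabd-8(17)-en-14-yl propanoate | C=C1CC[C@H]2C(C)(C)CCC[C@]2(C)[C@H]1CC[C@](C)(O)[C@@H](COC(C)=O)OC(=O)CC | target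

Total step count: 6. Longest linear sequence: 6 steps (1 to 12).

Steps most likely to fail

Step 5 (the new reaction). It may stall, C13 may ionise so that propanoate enters at C13 (giving the 13-ester with the wrong C13/C14 pattern), or the propanoyl group may shift to O15 during work-up. The fallback uses known chemistry and sets out from 8. Cs2CO3 (0.5 equiv) under CO2 (1 atm) in DMF with 3 Å MS at 40 °C turns the 2,3-epoxy alcohol into (5S,9S,10S,13S,14R)-13-hydroxylabd-8(17)-ene-14,15-diyl carbonate F3, the O15 carbonate anion opening C14 in a 5-exo SN2 step with inversion. K2CO3 in MeOH then gives (5S,9S,10S,13S,14R)-labd-8(17)-ene-13,14,15-triol F4. AcCl with 2,4,6-collidine in CH2Cl2 at −78 °C acetylates only the primary hydroxyl to give (5S,9S,10S,13S,14R)-13,14-dihydroxylabd-8(17)-en-15-yl acetate F5. (EtCO)2O with Et3N and catalytic DMAP in CH2Cl2 at 0 °C acylates the remaining secondary 14-OH, and the fallback comes back to the route at 12.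

Step 1. Permanganate may also attack the C8 methylene or degrade the ketone further. The fallback sets out from 1 and avoids alkene-cleaving oxidants altogether. Pyridinium chlorochromate, [C5H5NH][CrO3Cl], in CH2Cl2 effects the Babler–Dauben oxidative 1,3-transposition of the tertiary vinyl carbinol to (5S,9S,10S,13E)-labda-8(17),13-dien-15-al F1, formed with its 13Z isomer (about 2:1). The isomers are separated on AgNO3-impregnated silica and the Z isomer is recycled by equilibration. NaBH4 with CeCl3·7H2O in MeOH at 0 °C reduces F1 to 7, where the route is rejoined; steps 1 to 3 are replaced.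

Step 3. Carbometalation may be incomplete, the alkyne may be deprotonated, or capture by formaldehyde may be poor; step 2, which feeds it, can also give allene. The fallback sets out from 2. Horner–Wadsworth–Emmons olefination with (EtO)2P(O)CH2CO2Et and NaH in THF at reflux gives ethyl (5S,9S,10S,13E)-labda-8(17),13-dien-15-oate F2 (E/Z about 5:1, separated by chromatography). iBu2AlH in CH2Cl2 at −78 °C reduces F2 to 7, where the route is rejoined; steps 2 and 3 are replaced.

Further compounds
F1 | step 1 | (5S,9S,10S,13E)-labda-8(17),13-dien-15-al | C=C1CC[C@H]2C(C)(C)CCC[C@]2(C)[C@H]1CC/C(C)=C/C=O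
F2 | step 3 | ethyl (5S,9S,10S,13E)-labda-8(17),13-dien-15-oate | C=C1CC[C@H]2C(C)(C)CCC[C@]2(C)[C@H]1CC/C(C)=C/C(=O)OCC
F3 | step 5 | (5S,9S,10S,13S,14R)-13-hydroxylabd-8(17)-ene-14,15-diyl carbonate | C=C1CC[C@H]2C(C)(C)CCC[C@]2(C)[C@H]1CC[C@](C)(O)[C@H]3COC(=O)O3
F4 | step 5 | (5S,9S,10S,13S,14R)-labd-8(17)-ene-13,14,15-triol | C=C1CC[C@H]2C(C)(C)CCC[C@]2(C)[C@H]1CC[C@](C)(O)[C@@H](CO)O
F5 | step 5 | (5S,9S,10S,13S,14R)-13,14-dihydroxylabd-8(17)-en-15-yl acetate | C=C1CC[C@H]2C(C)(C)CCC[C@]2(C)[C@H]1CC[C@](C)(O)[C@@H](COC(C)=O)O
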